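**Retrosynthetic overview**

1. The target is traced back, by desilylation, hydrogenation of C13=C14 and saponification/Nef reaction, to nitro allylic alcohol 15. The C9 ketone is carried as a nitro group, and C14–C20 come from β-ketophosphonate 13 (HWE at the C13 aldehyde, CBS reduction at C15).
2. The only ring, the cyclopentane C8–C9–C10–C11–C12, is closed at C9–C10 by the C9 nitronate attacking the primary C10 bromide. This happens in the same flask in which C8–C12 is made by amine-catalysed Michael addition of aldehyde 9 (C10–C13) to nitroalkene 6 (C1–C9).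
3. Enabling feature: in the cyclopentanone ring the carbonyl carbon C9 lies between stereogenic C8 and an unsubstituted methylene C10, which is bonded to the oxygen-bearing C11. C9 can therefore be a nitro carbon (acyl-anion equivalent) and C10–C11 a bromohydrin silyl ether, while a formyl group (C13) on C12 keeps C12 epimerisable.
4. Stereocontrol: C8 by the amine catalyst, C11 from commercial hydroxy ester 7, C12 by equilibration to the all-trans ring (C12 and C9 epimers are funnelled), C15 by CBS reduction.
5. Fragments: 6 from cis-cyclooctene in two steps; 9 from 7 in two steps.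

Key step: step 5

Remark: prostaglandin numbering (C1–C20) is used for atoms; the nitro-bearing carbon C9 of 11, 12 and 14–16 should form as an epimer mixture that converges in step 8, so it is written without configuration.

**Route**

Step 1
Reactants: 1 cis-cyclooctene
Product: 3 methyl 8-oxooctanoate, via methoxy hydroperoxide 2 (not isolated)
Conditions: O3, CH2Cl2/MeOH, NaHCO3, −78 °C; then Ac2O, Et3N, CH2Cl2, 0 °C → rt
Reagents that add atoms: ozone (O=[O+][O-]); methanol (CO)
Why: Unsymmetrical ozonolysis: methanol traps the carbonyl oxide as the α-methoxy hydroperoxide at one terminus while the other becomes the aldehyde, and acetylation/base-induced fragmentation of the hydroperoxide gives the methyl ester; no stereocentre is formed.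

Step 2
Reactants: 3 methyl 8-oxooctanoate
Product: 6 methyl (E)-9-nitronon-8-enoate, via Henry adduct 4 (not isolated), via mesylate 5 (not isolated)
Conditions: MeNO2 (excess), Et3N (cat.), 0 °C → rt; evaporate; then MsCl, Et3N, CH2Cl2, −20 → 0 °C
Reagents that add atoms: nitromethane (C[N+](=O)[O-]); methanesulfonyl chloride (CS(=O)(=O)Cl, its atoms are carried by 5 only and lost again)
Why: Henry reaction followed by mesylation and E1cB elimination should give the conjugated nitroalkene, with the E geometry favoured thermodynamically; the remote ester is inert.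

Step 3
Reactants: 7 ethyl (S)-4-bromo-3-hydroxybutanoate
Product: 8 ethyl (S)-4-bromo-3-[(tert-butyldimethylsilyl)oxy]butanoate
Conditions: TBSOTf, 2,6-lutidine, CH2Cl2, −78 → 0 °C
Reagents that add atoms: tert-butyldimethylsilyl trifluoromethanesulfonate (CC(C)(C)[Si](C)(C)OS(=O)(=O)C(F)(F)F)
Why: O-Silylation with a silyl triflate and a hindered, weak base should protect the future C11 hydroxyl without epoxide closure onto the bromide; the stereocentre is not touched.

Step 4
Reactants: 8 ethyl (S)-4-bromo-3-[(tert-butyldimethylsilyl)oxy]butanoate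
Product: 9 (S)-4-bromo-3-[(tert-butyldimethylsilyl)oxy]butanal
Conditions: i-Bu2AlH (1.05 equiv), CH2Cl2, −78 °C; aq. KNaC4H4O6 work-up
Reagents that add atoms: none
Why: Partial ester reduction: the tetrahedral aluminium hemiacetal should persist at −78 °C and release the aldehyde only on work-up, leaving the primary bromide and the C11 centre unchanged.

Step 5
Reactants: 6 methyl (E)-9-nitronon-8-enoate; 9 (S)-4-bromo-3-[(tert-butyldimethylsilyl)oxy]butanal
Product: 12 methyl 7-[(1R,2R,3R)-3-[(tert-butyldimethylsilyl)oxy]-2-formyl-5-nitrocyclopentyl]heptanoate, via syn Michael adduct 10 (not isolated), via all-cis nitrocyclopentane aldehyde 11 (not isolated)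
Conditions: (S)-2-[diphenyl(trimethylsilyloxy)methyl]pyrrolidine (10 mol%), 4-nitrophenol (10 mol%), MeCN, 0 °C → rt; then dilute to 0.03 M, DBU (2 equiv), NaI (20 mol%), 0 °C → rt
Reagents that add atoms: none
Why: The enamine formed from 9 and the (S)-configured pyrrolidine adds through its unshielded face to nitroalkene 6 in an acyclic synclinal transition state (reaction type: diarylprolinol silyl ether-catalysed Michael addition of aldehydes to nitroalkenes), forming C8–C12 and giving syn adduct 10 with C8 fixed by the catalyst. DBU then deprotonates the CH2NO2 group, and the C9 nitronate displaces the primary bromide at C10 by SN2 C-alkylation (reaction type: intramolecular nitronate alkylation, helped by iodide exchange), which closes the cyclopentane ring C8–C9–C10–C11–C12 in the 5-exo-tet mode and first gives the all-cis aldehyde 11. C-alkylation is expected over O-alkylation because the latter would need a seven-membered nitronic ester, and the nitronate should react before any aldehyde enolate because the nitro group is by far the more acidic site. C12, α to the formyl group, then epimerises through its enol(ate) under DBU to the arrangement trans to both the C8 chain and the C11 silyl ether, so that C12 epimers of 10 and 11 are funnelled into 12 under thermodynamic control. C11 comes unchanged from 7 and has no acidic hydrogen; C9 forms as a mixture that is erased in step 8. The selectivity the step needs, reprotonation of the enolate instead of loss of silanolate from C11, should be secured by the poor leaving ability of the bulky silanolate and the strain relief on going from the all-cis to the all-trans ring.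

Step 6
Reactants: 12 methyl 7-[(1R,2R,3R)-3-[(tert-butyldimethylsilyl)oxy]-2-formyl-5-nitrocyclopentyl]heptanoate; 13 dimethyl (2-oxoheptyl)phosphonate
Product: 14 methyl 7-[(1R,2R,3R)-3-[(tert-butyldimethylsilyl)oxy]-5-nitro-2-[(E)-3-oxooct-1-enyl]cyclopentyl]heptanoate
Conditions: LiCl, i-Pr2NEt, MeCN, 0 °C → rt
Reagents that add atoms: none
Why: HWE olefination with a stabilised β-ketophosphonate under LiCl/amine conditions should give the E-enone; the base is too weak to cause loss of silanolate, and C12 is already in its thermodynamic configuration.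

Step 7
Reactants: 14 methyl 7-[(1R,2R,3R)-3-[(tert-butyldimethylsilyl)oxy]-5-nitro-2-[(E)-3-oxooct-1-enyl]cyclopentyl]heptanoate
Product: 15 methyl 7-[(1R,2R,3R)-3-[(tert-butyldimethylsilyl)oxy]-2-[(E,3S)-3-hydroxyoct-1-enyl]-5-nitrocyclopentyl]heptanoate
Conditions: (R)-2-methyl-CBS-oxazaborolidine (20 mol%), catecholborane, toluene, −78 °C
Reagents that add atoms: none
Why: CBS reduction: the (R)-oxazaborolidine should deliver hydride to the face of the C15 ketone that gives the (15S) alcohol (alkenyl as the large group, pentyl as the small one), under reagent control; nitro and ester groups are inert to catecholborane.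

Step 8
Reactants: 15 methyl 7-[(1R,2R,3R)-3-[(tert-butyldimethylsilyl)oxy]-2-[(E,3S)-3-hydroxyoct-1-enyl]-5-nitrocyclopentyl]heptanoate
Product: 17 7-[(1R,2R,3R)-3-[(tert-butyldimethylsilyl)oxy]-2-[(E,3S)-3-hydroxyoct-1-enyl]-5-oxocyclopentyl]heptanoic acid, via nitro acid 16 (not isolated)
Conditions: LiOH, THF/H2O, 0 °C → rt; then added to aq. TiCl3/NH4OAc (pH 5–6), 0 °C → rt
Reagents that add atoms: lithium hydroxide ([Li+].[OH-]); water (O)
Why: Saponification is done while C9 is still a nitro carbon, so no β-silyloxy ketone meets hydroxide; the lithium nitronate formed in the same medium then undergoes a reductive Nef reaction, in which trivalent titanium reduces it to the imine and the buffer hydrolyses this to the C9 ketone. C8, now α to the ketone, is already in the favoured trans arrangement.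

Step 9
Reactants: 17 7-[(1R,2R,3R)-3-[(tert-butyldimethylsilyl)oxy]-2-[(E,3S)-3-hydroxyoct-1-enyl]-5-oxocyclopentyl]heptanoic acid
Product: 18 7-[(1R,2R,3R)-3-[(tert-butyldimethylsilyl)oxy]-2-[(3S)-3-hydroxyoctyl]-5-oxocyclopentyl]heptanoic acid
Conditions: H2 (1 atm), Pd/C, EtOAc, rt
Reagents that add atoms: none
Why: Heterogeneous hydrogenation should saturate the disubstituted C13=C14 alkene while the ketone, acid and silyl ether stay intact; no stereocentre is touched.

Step 10
Reactants: 18 7-[(1R,2R,3R)-3-[(tert-butyldimethylsilyl)oxy]-2-[(3S)-3-hydroxyoctyl]-5-oxocyclopentyl]heptanoic acid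
Product: 19 13,14-dihydro-PGE1
Conditions: HF·pyridine, MeCN, 0 °C
Reagents that add atoms: none
Why: Fluoride-mediated desilylation under weakly acidic conditions should free the C11 hydroxyl without dehydration of the β-hydroxy ketone or epimerisation at C8.

**Compound list**

1 | cis-cyclooctene | C1CCCCC/C=C\1 | starting material
2 | 8-hydroperoxy-8-methoxyoctanal (not isolated) | O=CCCCCCCC(OC)OO | intermediate
3 | methyl 8-oxooctanoate | COC(=O)CCCCCCC=O | intermediate
4 | methyl 8-hydroxy-9-nitrononanoate, racemic (not isolated) | COC(=O)CCCCCCC(O)C[N+](=O)[O-] | intermediate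
5 | methyl 8-(methanesulfonyloxy)-9-nitrononanoate, racemic (not isolated) | COC(=O)CCCCCCC(OS(C)(=O)=O)C[N+](=O)[O-] | intermediate
6 | methyl (E)-9-nitronon-8-enoate | COC(=O)CCCCCC/C=C/[N+](=O)[O-] | intermediate
7 | ethyl (S)-4-bromo-3-hydroxybutanoate | CCOC(=O)C[C@H](O)CBr | starting material
8 | ethyl (S)-4-bromo-3-[(tert-butyldimethylsilyl)oxy]butanoate | CCOC(=O)C[C@H](O[Si](C)(C)C(C)(C)C)CBr | intermediate
9 | (S)-4-bromo-3-[(tert-butyldimethylsilyl)oxy]butanal | O=CC[C@H](O[Si](C)(C)C(C)(C)C)CBr | intermediate
10 | methyl (8R,9S,10S)-11-bromo-10-[(tert-butyldimethylsilyl)oxy]-9-formyl-8-(nitromethyl)undecanoate, syn Michael adduct (not isolated) | O=C[C@H]([C@@H](CBr)O[Si](C)(C)C(C)(C)C)[C@H](C[N+](=O)[O-])CCCCCCC(=O)OC | intermediate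
11 | methyl 7-[(1R,2S,3R)-3-[(tert-butyldimethylsilyl)oxy]-2-formyl-5-nitrocyclopentyl]heptanoate, all-cis at C8/C12/C11, C9 epimers (not isolated) | O=C[C@@H]1[C@H](O[Si](C)(C)C(C)(C)C)CC([N+](=O)[O-])[C@@H]1CCCCCCC(=O)OC | intermediate
12 | methyl 7-[(1R,2R,3R)-3-[(tert-butyldimethylsilyl)oxy]-2-formyl-5-nitrocyclopentyl]heptanoate, all-trans at C8/C12/C11, C9 epimers | O=C[C@H]1[C@H](O[Si](C)(C)C(C)(C)C)CC([N+](=O)[O-])[C@@H]1CCCCCCC(=O)OC | intermediate
13 | dimethyl (2-oxoheptyl)phosphonate | CCCCCC(=O)CP(=O)(OC)OC | starting material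
14 | methyl 7-[(1R,2R,3R)-3-[(tert-butyldimethylsilyl)oxy]-5-nitro-2-[(E)-3-oxooct-1-enyl]cyclopentyl]heptanoate, C9 epimers | CCCCCC(=O)/C=C/[C@H]1[C@H](O[Si](C)(C)C(C)(C)C)CC([N+](=O)[O-])[C@@H]1CCCCCCC(=O)OC | intermediate
15 | methyl 7-[(1R,2R,3R)-3-[(tert-butyldimethylsilyl)oxy]-2-[(E,3S)-3-hydroxyoct-1-enyl]-5-nitrocyclopentyl]heptanoate, C9 epimers | CCCCC[C@H](O)/C=C/[C@H]1[C@H](O[Si](C)(C)C(C)(C)C)CC([N+](=O)[O-])[C@@H]1CCCCCCC(=O)OC | intermediate
16 | 7-[(1R,2R,3R)-3-[(tert-butyldimethylsilyl)oxy]-2-[(E,3S)-3-hydroxyoct-1-enyl]-5-nitrocyclopentyl]heptanoic acid, C9 epimers, present as its lithium carboxylate/nitronate (not isolated) | CCCCC[C@H](O)/C=C/[C@H]1[C@H](O[Si](C)(C)C(C)(C)C)CC([N+](=O)[O-])[C@@H]1CCCCCCC(=O)O | intermediate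
17 | 7-[(1R,2R,3R)-3-[(tert-butyldimethylsilyl)oxy]-2-[(E,3S)-3-hydroxyoct-1-enyl]-5-oxocyclopentyl]heptanoic acid (11-O-TBS-PGE1) | CCCCC[C@H](O)/C=C/[C@H]1[C@H](O[Si](C)(C)C(C)(C)C)CC(=O)[C@@H]1CCCCCCC(=O)O | intermediate
18 | 7-[(1R,2R,3R)-3-[(tert-butyldimethylsilyl)oxy]-2-[(3S)-3-hydroxyoctyl]-5-oxocyclopentyl]heptanoic acid | CCCCC[C@H](O)CC[C@H]1[C@H](O[Si](C)(C)C(C)(C)C)CC(=O)[C@@H]1CCCCCCC(=O)O | intermediate
19 | 13,14-dihydro-PGE1, 7-[(1R,2R,3R)-3-hydroxy-2-[(3S)-3-hydroxyoctyl]-5-oxocyclopentyl]heptanoic acid | CCCCC[C@H](O)CC[C@H]1[C@H](O)CC(=O)[C@@H]1CCCCCCC(=O)O | target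

**Step count and risks**

Total step count: 10. Longest linear sequence: 8 steps (steps 1, 2, 5, 6, 7, 8, 9, 10).

Steps most likely to fail:

1. Step 5. What may go wrong: in the DBU phase, loss of silanolate from C11 through the aldehyde enolate (E1cB) may run faster than the C12 epimerisation, and intermolecular nitro-aldol reactions may compete with ring closure.
 Fallback (sets out from 6, 9 and 13, comes back at 17): the stereochemical plan is inverted so that no aldehyde is exposed to DBU. The Michael addition is run with the enantiomeric catalyst, (R)-2-[diphenyl(trimethylsilyloxy)methyl]pyrrolidine, which should give the 8-epi Michael adduct F1, with C12 already as in the target and C8 epimeric. Without isolation, F1 is olefinated with 13 (LiCl, i-Pr2NEt, MeCN) to the acyclic enone F2, which locks C12. DBU/NaI in dilute MeCN then closes the same C9–C10 bond by nitronate alkylation to the 8-epi nitrocyclopentane enone F3. CBS reduction as in step 7 should give the 8-epi allylic alcohol F4, and LiOH followed by buffered TiCl3 as in step 8 should give, through the 8-epi nitro acid F5, the 8-epi keto acid F6. Its C8 centre, now α to the C9 ketone and cis to the C12 chain, is equilibrated to the trans arrangement with KOAc in MeOH at rt, which gives 17.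

2. Step 8. What may go wrong: the titanium-mediated reduction may stall at the oxime stage, or the acidic titanium medium may cleave the silyl ether and start dehydration of the β-oxygenated ketone.
 Fallback (sets out from 15, comes back at 19): the carbonyl is unveiled oxidatively after the alkene is gone, and the ester is cleaved last by an enzyme. Hydrogenation of 15 with H2 and RhCl(PPh3)3 in benzene/EtOH, which leaves the nitro group alone, should give the 13,14-dihydro nitro ester F7. Its sodium nitronate (NaOMe, MeOH, −78 °C) is cleaved with O3, then Me2S, to the 11-O-TBS-13,14-dihydro-PGE1 methyl ester F8. HF·pyridine in MeCN gives the 13,14-dihydro-PGE1 methyl ester F9, and porcine liver esterase in pH 7 phosphate buffer hydrolyses the ester to 19.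

3. Step 7. What may go wrong: poor facial selectivity in hydride delivery to the C15 ketone, which is remote from the ring stereocentres, so that C15 epimers would have to be separated.
 Fallback (sets out from 12, comes back at 15): C15 is taken from the chiral pool and C13=C14 is made by cross-metathesis. Wittig methylenation of 12 with Ph3P=CH2 (from Ph3PCH3Br and KN(SiMe3)2, excess, THF, −78 → 0 °C) should give the vinylcyclopentane F10. Cross-metathesis of F10 with commercial (S)-oct-1-en-3-ol (CCCCC[C@H](O)C=C, excess) and second-generation Hoveyda–Grubbs catalyst in CH2Cl2 at 40 °C should give the E-allylic alcohol 15 directly.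

**Further compounds**

F1 | step 5 | 8-epi Michael adduct, methyl (8S,9R,10S)-11-bromo-10-[(tert-butyldimethylsilyl)oxy]-9-formyl-8-(nitromethyl)undecanoate (not isolated) | O=C[C@@H]([C@@H](CBr)O[Si](C)(C)C(C)(C)C)[C@@H](C[N+](=O)[O-])CCCCCCC(=O)OC
F2 | step 5 | acyclic enone, E-enone from F1 and 13 with C11 and C12 as in the target and C8 epimeric | CCCCCC(=O)/C=C/[C@@H]([C@@H](CBr)O[Si](C)(C)C(C)(C)C)[C@@H](C[N+](=O)[O-])CCCCCCC(=O)OC
F3 | step 5 | 8-epi nitrocyclopentane enone, C8 epimer of 14 | CCCCCC(=O)/C=C/[C@H]1[C@H](O[Si](C)(C)C(C)(C)C)CC([N+](=O)[O-])[C@H]1CCCCCCC(=O)OC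
F4 | step 5 | 8-epi allylic alcohol, C8 epimer of 15 | CCCCC[C@H](O)/C=C/[C@H]1[C@H](O[Si](C)(C)C(C)(C)C)CC([N+](=O)[O-])[C@H]1CCCCCCC(=O)OC
F5 | step 5 | 8-epi nitro acid, C8 epimer of 16 (not isolated) | CCCCC[C@H](O)/C=C/[C@H]1[C@H](O[Si](C)(C)C(C)(C)C)CC([N+](=O)[O-])[C@H]1CCCCCCC(=O)O
F6 | step 5 | 8-epi keto acid, C8 epimer of 17 | CCCCC[C@H](O)/C=C/[C@H]1[C@H](O[Si](C)(C)C(C)(C)C)CC(=O)[C@H]1CCCCCCC(=O)O
F7 | step 8 | 13,14-dihydro nitro ester, methyl 7-[(1R,2R,3R)-3-[(tert-butyldimethylsilyl)oxy]-2-[(3S)-3-hydroxyoctyl]-5-nitrocyclopentyl]heptanoate | CCCCC[C@H](O)CC[C@H]1[C@H](O[Si](C)(C)C(C)(C)C)CC([N+](=O)[O-])[C@@H]1CCCCCCC(=O)OC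
F8 | step 8 | 11-O-TBS-13,14-dihydro-PGE1 methyl ester | CCCCC[C@H](O)CC[C@H]1[C@H](O[Si](C)(C)C(C)(C)C)CC(=O)[C@@H]1CCCCCCC(=O)OC
F9 | step 8 | 13,14-dihydro-PGE1 methyl ester | CCCCC[C@H](O)CC[C@H]1[C@H](O)CC(=O)[C@@H]1CCCCCCC(=O)OC
F10 | step 7 | vinylcyclopentane, methyl 7-[(1R,2R,3R)-3-[(tert-butyldimethylsilyl)oxy]-2-ethenyl-5-nitrocyclopentyl]heptanoate | C=C[C@H]1[C@H](O[Si](C)(C)C(C)(C)C)CC([N+](=O)[O-])[C@@H]1CCCCCCC(=O)OC
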